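Lobatin B is disconnected at C1–C10, the bond joining the ketone carbon and the quaternary ether carbon of the 3(2H)-furanone ring. An anionic oxy-Cope rearrangement makes this bond while cutting C3–C8, so the six-membered ring of (S)-carvone (C3–C8) is enlarged by four atoms to the ten-membered carbocycle C1–C10 in one operation, delivering the C3 ketone, the Z-C4=C5 enone, an E-C8=C9 alkene for later dihydroxylation and the C10 stereocentre. The precursor is a carvone-derived cyclohex-2-en-1-ol bearing a (Z)-2-(4-methoxybenzyloxy)vinyl group on the carbinol carbon C3 and, trans to it, an (E)-2-(4-methoxybenzyloxy)prop-1-enyl group on C8, with silyl ethers at C6 and C12.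

Key step: step 11

Numbering: target (germacrane) numbering is used for every intermediate. The carvone ring is C3 (C=O), C4 (C–Me), C5, C6, C7, C8; the side chain is C11 (=C13H2) and C12. PMB = 4-methoxybenzyl.

Remark on the chemistry: the C1 configuration formed in step 11 is removed in step 18, so the Z geometry of the C1=C2 enol ether is chosen only because the Z-vinyllithium is the more stable reagent.

Design choices:
- Both enol-ether oxygens carry PMB. One ynol ether then serves both alkenyl units, a benzylic alkoxide is a poor leaving group from the enolate of step 11, and one DDQ step frees C1–OH and C10–OH.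
- C12 is oxygenated on carvone itself, so the methylene lactone is complete before osmylation and no late allylic oxidation is needed.

Assumption on numbering: metal alkoxides that differ from a numbered alcohol only by O–H deprotonation are not numbered separately outside the key step.

Step 1
Reactants: 1 (S)-(+)-carvone
Product: 2 (S)-12-chlorocarvone
Conditions: Ca(OCl)2, CO2 (dry ice), CH2Cl2/H2O, 0 °C
Reagents that add atoms: calcium hypochlorite, [Ca+2].[O-]Cl.[O-]Cl
Why: Ene-type allylic chlorination of the electron-rich 1,1-disubstituted alkene by hypochlorous acid (the enone alkene is too electron-poor to compete) functionalises C12 without touching C7.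

Step 2
Reactants: 2 (S)-12-chlorocarvone
Product: 4 (S)-12-hydroxycarvone, via 12-acetoxycarvone 3 (not isolated)
Conditions: KOAc, n-Bu4NI (cat.), DMF, 50 °C; then K2CO3 (cat.), MeOH, 0 °C
Reagents that add atoms: potassium acetate, CC(=O)[O-].[K+]
Why: SN2 displacement of the primary allylic chloride by acetate followed by base-catalysed transesterification (methanolysis) of the acetate gives the C12 alcohol; no stereocentre is involved.

Step 3
Reactants: 4 (S)-12-hydroxycarvone
Product: 5 linear bis(trimethylsilyl) dienol ether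
Conditions: TMSCl, NaI, Et3N, MeCN, 0 °C → rt
Reagents that add atoms: chlorotrimethylsilane, C[Si](C)(C)Cl
Why: Soft enolisation with in situ iodotrimethylsilane/triethylamine under equilibrating conditions removes the γ-hydrogen at C6 and should give the through-conjugated (thermodynamic) silyl dienol ether C3=C4–C5=C6, while the C12 hydroxyl is silylated.

Step 4
Reactants: 5 linear bis(trimethylsilyl) dienol ether
Product: 7 (4R,5S)-6,12-dihydroxycarvone (C6–OH trans to the C7 side chain), via C3/C6 endoperoxide 6 (not isolated)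
Conditions: O2, tetraphenylporphyrin (cat.), visible light, CH2Cl2, −78 °C; then PPh3, MeOH, −78 °C → rt
Reagents that add atoms: dioxygen, O=O
Why: [4+2] cycloaddition of singlet oxygen to the s-cis diene C3=C4–C5=C6 should occur on the face anti to the adjacent C7 side chain, so the new C6–O bond is trans to C7; phosphine reduction and methanolysis of the silyl peroxyketal unveil the γ-hydroxy enone and the C12 alcohol.

Step 5
Reactants: 7 (4R,5S)-6,12-dihydroxycarvone
Product: 8 6,12-bis-O-TBS enone
Conditions: TBSCl, imidazole, DMF, rt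
Reagents that add atoms: tert-butyldimethylsilyl chloride, CC(C)(C)[Si](C)(C)Cl
Why: Standard silyl ether formation (Corey conditions) on both hydroxyls; stereocentres are untouched.

Step 6
Reactants: 9 4-methoxybenzyl alcohol; 10 trichloroethylene
Product: 14 ethynyl 4-methoxybenzyl ether, via (E)-1,2-dichlorovinyl PMB ether 11 (not isolated), via chloroethynyl PMB ether 12 (not isolated), via lithium PMB-oxyacetylide 13 (not isolated)
Conditions: KH, THF, 0 °C; Cl2C=CHCl, −50 °C → rt; n-BuLi (2.3 equiv), −78 °C; MeOH, −78 °C
Reagents that add atoms: none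
Why: Greene ynol ether synthesis: the alkoxide of 9 adds to the dichloroacetylene equivalent generated from trichloroethylene, butyllithium effects elimination and chlorine–lithium exchange, and cold protonation gives the ethynyl ether, which is kept below 0 °C because benzyl-type ynol ethers rearrange on warming.

Step 7
Reactants: 14 ethynyl 4-methoxybenzyl ether
Product: 16 (E)-1-iodo-2-(PMB-oxy)prop-1-ene, via E-alkenylcopper 15 (not isolated)
Conditions: MeMgBr, CuBr·SMe2, THF/Et2O, −40 °C; 14, −40 → −20 °C; I2, −78 °C
Reagents that add atoms: methylmagnesium bromide, C[Mg]Br; iodine, II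
Why: syn-Carbocupration of the ynol ether places methyl on the oxygen-bearing carbon and copper on the terminal carbon, and iodinolysis with retention gives the E iodide (iodine cis to methyl, trans to the ether oxygen).

Step 8
Reactants: 14 ethynyl 4-methoxybenzyl ether
Product: 17 (Z)-tributyl[2-(PMB-oxy)vinyl]stannane
Conditions: Bu3SnH, Et3B (cat.), air, toluene, −20 °C
Reagents that add atoms: tributyltin hydride, CCCC[SnH](CCCC)CCCC
Why: Radical hydrostannation initiated by triethylborane at low temperature adds the tin radical to the terminal carbon and should give the kinetic anti-addition (Z) β-alkoxyvinylstannane.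

Step 9
Reactants: 8 6,12-bis-O-TBS enone; 16 (E)-1-iodo-2-(PMB-oxy)prop-1-ene
Product: 20 C8-alkenyl ketone (C8 substituent trans to the C7 side chain), via lithium dienolate 18 (not isolated), via chlorozinc dienolate 19 (not isolated)
Conditions: LiHMDS, THF, −78 °C; ZnCl2, −78 → 0 °C; 16, Pd(dba)2 (5 mol%), Q-Phos (5 mol%), THF, rt
Reagents that add atoms: none
Why: Palladium-catalysed α-alkenylation of a ketone enolate (Negishi-type coupling of the kinetic α′ zinc enolate with the alkenyl iodide, geometry retained) forms C8–C9; the new C8 centre should be trans to the C7 side chain because coupling occurs anti to it and the epimerisable centre also prefers the diequatorial arrangement.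

Step 10
Reactants: 20 C8-alkenyl ketone; 17 (Z)-tributyl[2-(PMB-oxy)vinyl]stannane
Product: 22 trans-dialkenyl cyclohexenol (rearrangement precursor), via Z-vinyllithium 21 (not isolated)
Conditions: 17, n-BuLi, THF, −78 °C; then 20 premixed with LaCl3·2LiCl (30 mol%), THF, −78 °C; H2O
Reagents that add atoms: none
Why: Tin–lithium exchange with retention gives the Z-vinyllithium, whose Lewis-acid-promoted 1,2-addition (La(III) suppresses enolisation) should occur on the carbonyl face opposite the adjacent C8 alkenyl group, setting C3 with the two alkenyl groups trans (hydroxyl cis to the C8 substituent).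

Step 11
Reactants: 22 trans-dialkenyl cyclohexenol (rearrangement precursor)
Product: 25 (4Z,8E)-cyclodeca-4,8-dien-3-one, via potassium alkoxide 23 (not isolated), via potassium enolate 24 (not isolated)
Conditions: KHMDS, 18-crown-6, THF, −78 → 0 °C; then AcOH/THF, −78 °C
Reagents that add atoms: none
Why: Deprotonation gives tertiary allylic alkoxide 23, whose oxyanion weakens C3–C8 so that the 1,5-diene C1=C2–C3–C8–C9=C10 undergoes a concerted [3,3]-sigmatropic shift (anionic oxy-Cope rearrangement, the known ring expansion of trans-1,2-dialkenylcyclohexanols to cyclodec-5-enones), forming C1–C10, cutting C3–C8 and leaving cross-conjugated enolate 24, which is protonated at C2 at −78 °C. The ten-membered carbocycle is not closed end to end: it results from four-atom enlargement of the C3–C8 six-membered ring through a six-centre chair array, so the cis ring alkene becomes Z-C4=C5 and the trans-diequatorial alkenyl groups give E-C8=C9. C10 is set by the E geometry of the C9=C10 enol ether (methyl axial, OPMB equatorial) in the only accessible chair, whose sense is fixed by the C7-derived trans relationships at C8 and C3; this places the methyl and the ether oxygen as in the target. C1 is set by the Z enol ether (OPMB axial) but is erased in step 18. The step needs the [3,3] shift to win over fragmentation and over the alternative diene C5=C4–C3–C8–C9=C10, and it needs the β-alkoxy enolate to survive; the chair with both ring carbons equatorial (not open to the endocyclic alkene), the poor leaving-group ability of a benzylic alkoxide, the orthogonality of the C1–O bond to the nascent enolate π system and the cold acidic quench should secure these.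

Step 12
Reactants: 25 (4Z,8E)-cyclodeca-4,8-dien-3-one
Product: 26 C6,C12-diol
Conditions: HF·pyridine, pyridine, THF, 0 °C → rt
Reagents that add atoms: none
Why: Fluoride cleavage of both silyl ethers under pyridine-buffered conditions leaves the PMB ethers, the β-alkoxy ketone and all stereocentres untouched, and dehydration of any C3/C6 hemiketal to a furan is disfavoured by the strain of the bridged ring.

Step 13
Reactants: 26 C6,C12-diol
Product: 29 trans-fused α-methylene γ-lactone, via hydroxy enal 27 (not isolated), via lactol 28 (not isolated)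
Conditions: TEMPO (20 mol%), PhI(OAc)2 (2.5 equiv), CH2Cl2, rt
Reagents that add atoms: none
Why: TEMPO/PhI(OAc)2 oxidative lactonisation: the primary allylic alcohol is oxidised selectively to the enal, the C6 hydroxyl closes the γ-lactol (5-exo-trig) and this is oxidised to the α-methylene γ-lactone, trans-fused as dictated by C6 and C7.

Step 14
Reactants: 29 trans-fused α-methylene γ-lactone
Product: 30 C8,C9-diol
Conditions: OsO4 (5 mol%), NMO, acetone/H2O, 0 °C
Reagents that add atoms: osmium tetroxide, O=[Os](=O)(=O)=O; N-methylmorpholine N-oxide, C[N+]1([O-])CCOCC1; water, O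
Why: Upjohn dihydroxylation should attack the only electron-rich alkene (methylene lactone and enone are deactivated), syn addition to the E alkene fixes the C8/C9 relationship, and the face is expected anti to the allylic C10–O bond on the outer face of the ring alkene (Kishi's rule: new C9–OH erythro to C10–OPMB), which corresponds to the target configuration.

Step 15
Reactants: 30 C8,C9-diol
Product: 31 C8 isovalerate
Conditions: isovaleric anhydride (1.1 equiv), DMAP (cat.), Et3N, CH2Cl2, −20 °C
Reagents that add atoms: isovaleric anhydride, CC(C)CC(=O)OC(=O)CC(C)C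
Why: DMAP-catalysed acylation should discriminate the C8 hydroxyl (flanked by a methine) from the neopentyl-type C9 hydroxyl next to the quaternary C10; low temperature limits acyl migration and translactonisation.

Step 16
Reactants: 31 C8 isovalerate
Product: 32 C9 triethylsilyl ether
Conditions: TESOTf, 2,6-lutidine, CH2Cl2, −78 °C
Reagents that add atoms: triethylsilyl trifluoromethanesulfonate, CC[Si](CC)(CC)OS(=O)(=O)C(F)(F)F
Why: Silylation of the remaining hindered secondary alcohol with the silyl triflate masks C9–OH so that only C1–OH is oxidised in step 18.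

Step 17
Reactants: 32 C9 triethylsilyl ether
Product: 33 C1,C10-diol
Conditions: DDQ (2.5 equiv), CH2Cl2/pH 7 buffer, 0 °C → rt
Reagents that add atoms: none
Why: Oxidative cleavage of both PMB ethers by DDQ (hydride abstraction to benzylic oxocarbenium ions, then hydrolysis) in buffered medium should free C1–OH and the tertiary C10–OH without affecting the silyl ether, the esters or the alkenes.

Step 18
Reactants: 33 C1,C10-diol
Product: 34 α′-hydroxy 1,3-diketone
Conditions: Dess–Martin periodinane, pyridine, CH2Cl2, 0 °C → rt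
Reagents that add atoms: none
Why: Dess–Martin oxidation converts the only free secondary alcohol (C1) into the ketone; the tertiary C10 alcohol cannot be oxidised and C1 loses its stereocentre.

Step 19
Reactants: 34 α′-hydroxy 1,3-diketone
Product: 37 lobatin B, via C3 hemiketal 35 (not isolated), via 9-O-TES lobatin B 36 (not isolated)
Conditions: p-TsOH·H2O (cat.), THF/H2O, rt
Reagents that add atoms: none
Why: Acid-catalysed cyclodehydration of the α′-hydroxy 1,3-diketone to the 3(2H)-furanone (5-exo-trig attack of C10–OH on the C3 carbonyl, loss of water from the hemiketal) with concomitant hydrolysis of the triethylsilyl ether; C10 keeps its configuration because its C–O bond is not broken.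

Compound list

1 | (S)-(+)-carvone | CC(=C)[C@H]1CC=C(C)C(=O)C1 | starting material
2 | (S)-12-chlorocarvone, (5S)-5-(3-chloroprop-1-en-2-yl)-2-methylcyclohex-2-en-1-one | ClCC(=C)[C@H]1CC=C(C)C(=O)C1 | intermediate
3 | (S)-12-acetoxycarvone | CC(=O)OCC(=C)[C@H]1CC=C(C)C(=O)C1 | intermediate (not isolated)
4 | (S)-12-hydroxycarvone, (5S)-5-(3-hydroxyprop-1-en-2-yl)-2-methylcyclohex-2-en-1-one | OCC(=C)[C@H]1CC=C(C)C(=O)C1 | intermediate
5 | 2-methyl-1-(trimethylsilyloxy)-5-[3-(trimethylsilyloxy)prop-1-en-2-yl]cyclohexa-1,3-diene, C7 as in carvone | C[Si](C)(C)OCC(=C)[C@H]1C=CC(C)=C(O[Si](C)(C)C)C1 | intermediate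
6 | 2,3-dioxabicyclo[2.2.2]oct-5-ene endoperoxide bridging C3 (OTMS) and C6, peroxide anti to the C7 side chain | CC1=C[C@H]2OO[C@]1(O[Si](C)(C)C)C[C@H]2C(=C)CO[Si](C)(C)C | intermediate (not isolated)
7 | (4R,5S)-4-hydroxy-5-(3-hydroxyprop-1-en-2-yl)-2-methylcyclohex-2-en-1-one (C6–OH trans to the C7 side chain) | CC1=C[C@@H](O)[C@H](C(=C)CO)CC1=O | intermediate
8 | 6,12-bis-O-TBS ether of 7 | CC1=C[C@@H](O[Si](C)(C)C(C)(C)C)[C@H](C(=C)CO[Si](C)(C)C(C)(C)C)CC1=O | intermediate
9 | 4-methoxybenzyl alcohol | COc1ccc(CO)cc1 | starting material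
10 | trichloroethylene | ClC=C(Cl)Cl | starting material
11 | (E)-1,2-dichlorovinyl 4-methoxybenzyl ether | Cl/C=C(/Cl)OCc1ccc(OC)cc1 | intermediate (not isolated)
12 | chloroethynyl 4-methoxybenzyl ether | ClC#COCc1ccc(OC)cc1 | intermediate (not isolated)
13 | lithium (4-methoxybenzyloxy)acetylide | [Li]C#COCc1ccc(OC)cc1 | intermediate (not isolated)
14 | ethynyl 4-methoxybenzyl ether | C#COCc1ccc(OC)cc1 | intermediate
15 | (E)-2-(4-methoxybenzyloxy)prop-1-enylcopper | [Cu]/C=C(\C)OCc1ccc(OC)cc1 | intermediate (not isolated)
16 | (E)-1-iodo-2-(4-methoxybenzyloxy)prop-1-ene | I/C=C(\C)OCc1ccc(OC)cc1 | intermediate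
17 | (Z)-tributyl[2-(4-methoxybenzyloxy)vinyl]stannane | CCCC[Sn](CCCC)(CCCC)/C=C\OCc1ccc(OC)cc1 | intermediate
18 | lithium C3(O)=C8 dienolate of 8 | CC1=C[C@@H](O[Si](C)(C)C(C)(C)C)[C@H](C(=C)CO[Si](C)(C)C(C)(C)C)C=C1O[Li] | intermediate (not isolated)
19 | chlorozinc C3(O)=C8 dienolate of 8 | CC1=C[C@@H](O[Si](C)(C)C(C)(C)C)[C@H](C(=C)CO[Si](C)(C)C(C)(C)C)C=C1O[Zn]Cl | intermediate (not isolated)
20 | enone 8 carrying at C8, trans to the C7 side chain, an (E)-2-(PMB-oxy)prop-1-enyl group | CC1=C[C@@H](O[Si](C)(C)C(C)(C)C)[C@H](C(=C)CO[Si](C)(C)C(C)(C)C)[C@@H](/C=C(\C)OCc2ccc(OC)cc2)C1=O | intermediate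
21 | (Z)-2-(4-methoxybenzyloxy)vinyllithium | [Li]/C=C\OCc1ccc(OC)cc1 | intermediate (not isolated)
22 | cyclohex-2-en-1-ol with C3–OH and (Z)-2-(PMB-oxy)vinyl on C3, (E)-2-(PMB-oxy)prop-1-enyl on C8 (alkenyl groups trans, OH cis to the C8 group), C7 side chain trans to the C8 group, C6–OTBS trans to C7 | CC1=C[C@@H](O[Si](C)(C)C(C)(C)C)[C@H](C(=C)CO[Si](C)(C)C(C)(C)C)[C@@H](/C=C(\C)OCc2ccc(OC)cc2)[C@]1(O)/C=C\OCc3ccc(OC)cc3 | intermediate
23 | potassium alkoxide of 22 | CC1=C[C@@H](O[Si](C)(C)C(C)(C)C)[C@H](C(=C)CO[Si](C)(C)C(C)(C)C)[C@@H](/C=C(\C)OCc2ccc(OC)cc2)[C@]1([O-])/C=C\OCc3ccc(OC)cc3.[K+] | intermediate (not isolated)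
24 | potassium C2=C3 enolate of the ten-membered ring (C1 and C4 trans across C2=C3) | CC(C)(C)[Si](C)(C)O[C@@H]1/C=C(/C)\C([O-])=C\[C@H](OCc3ccc(OC)cc3)[C@](C)(OCc2ccc(OC)cc2)/C=C/[C@H]1C(=C)CO[Si](C)(C)C(C)(C)C.[K+] | intermediate (not isolated)
25 | (4Z,8E)-cyclodeca-4,8-dien-3-one: C1–OPMB, C10(Me)–OPMB, C6–OTBS, C7–C(=CH2)CH2OTBS, 4-methyl | CC(C)(C)[Si](C)(C)O[C@@H]1/C=C(/C)C(=O)C[C@H](OCc3ccc(OC)cc3)[C@](C)(OCc2ccc(OC)cc2)/C=C/[C@H]1C(=C)CO[Si](C)(C)C(C)(C)C | intermediate
26 | C6,C12-diol of 25 | O[C@@H]1/C=C(/C)C(=O)C[C@H](OCc3ccc(OC)cc3)[C@](C)(OCc2ccc(OC)cc2)/C=C/[C@H]1C(=C)CO | intermediate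
27 | C6-hydroxy C12-enal | O[C@@H]1/C=C(/C)C(=O)C[C@H](OCc3ccc(OC)cc3)[C@](C)(OCc2ccc(OC)cc2)/C=C/[C@H]1C(=C)C=O | intermediate (not isolated)
28 | C12 lactol (O bridging C6 and C12) | C=C1C(O)O[C@@H]2/C=C(/C)C(=O)C[C@H](OCc3ccc(OC)cc3)[C@](C)(OCc4ccc(OC)cc4)/C=C/[C@@H]12 | intermediate (not isolated)
29 | trans-fused 6,12-olide (α-methylene γ-lactone) with C3 ketone, Z-C4=C5, E-C8=C9, C1–OPMB, C10–OPMB | C=C1C(=O)O[C@@H]2/C=C(/C)C(=O)C[C@H](OCc3ccc(OC)cc3)[C@](C)(OCc4ccc(OC)cc4)/C=C/[C@@H]12 | intermediate
30 | C8,C9-diol of 29 (C8, C9 configured as in the target) | C=C1C(=O)O[C@@H]2/C=C(/C)C(=O)C[C@H](OCc3ccc(OC)cc3)[C@](C)(OCc4ccc(OC)cc4)[C@H](O)[C@@H](O)[C@@H]12 | intermediate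
31 | C8 isovalerate (3-methylbutanoate) of 30 | C=C1C(=O)O[C@@H]2/C=C(/C)C(=O)C[C@H](OCc3ccc(OC)cc3)[C@](C)(OCc4ccc(OC)cc4)[C@H](O)[C@@H](OC(=O)CC(C)C)[C@@H]12 | intermediate
32 | C9 triethylsilyl ether of 31 | C=C1C(=O)O[C@@H]2/C=C(/C)C(=O)C[C@H](OCc3ccc(OC)cc3)[C@](C)(OCc4ccc(OC)cc4)[C@H](O[Si](CC)(CC)CC)[C@@H](OC(=O)CC(C)C)[C@@H]12 | intermediate
33 | C1,C10-diol (both PMB groups removed) | C=C1C(=O)O[C@@H]2/C=C(/C)C(=O)C[C@H](O)[C@](C)(O)[C@H](O[Si](CC)(CC)CC)[C@@H](OC(=O)CC(C)C)[C@@H]12 | intermediate
34 | C1,C3-diketone with tertiary C10–OH | C=C1C(=O)O[C@@H]2/C=C(/C)C(=O)CC(=O)[C@](C)(O)[C@H](O[Si](CC)(CC)CC)[C@@H](OC(=O)CC(C)C)[C@@H]12 | intermediate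
35 | C3 hemiketal (C10–O–C3 bridge, C1 ketone) | C=C1C(=O)O[C@@H]2/C=C(/C)C3(O)CC(=O)[C@](C)(O3)[C@H](O[Si](CC)(CC)CC)[C@@H](OC(=O)CC(C)C)[C@@H]12 | intermediate (not isolated)
36 | 9-O-triethylsilyl lobatin B | C=C1C(=O)O[C@@H]2/C=C(/C)C3=CC(=O)[C@](C)(O3)[C@H](O[Si](CC)(CC)CC)[C@@H](OC(=O)CC(C)C)[C@@H]12 | intermediate (not isolated)
37 | lobatin B | C=C1C(=O)O[C@@H]2/C=C(/C)C3=CC(=O)[C@](C)(O3)[C@H](O)[C@@H](OC(=O)CC(C)C)[C@@H]12 | target

Total step count: 19 steps.
Longest linear sequence: 16 steps from (S)-carvone (steps 1–5 and 9–19). Steps 6–8 form the side branch from 4-methoxybenzyl alcohol and trichloroethylene.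

Steps most likely to fail

Step 11. The potassium enolate may expel the C1 4-methoxybenzyloxide (E1cB) once formed, or the alkoxide may fragment before the sigmatropic shift takes place. The fallback is a neutral siloxy-Cope rearrangement that keeps the disconnection but never generates a free enolate. It sets out from 22, which is silylated (TMSOTf, 2,6-lutidine, −78 °C) to the tertiary trimethylsilyl ether F1. Heating F1 in degassed xylene (150–170 °C, base-washed vessel) should give, through the same chair, the ring-enlarged trimethylsilyl enol ether F2. Mild methanolysis (PPTS, MeOH, 0 °C) then releases ketone 25, where the route is rejoined.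

Step 9. Reductive elimination from the alkenylpalladium enolate may be slow, so that proton exchange between product and enolate leads to double alkenylation or to migration of the enol-ether double bond into conjugation. The fallback reverses the polarity at C8. It sets out from 8, which is brominated through its lithium enolate (LiHMDS; NBS, −78 °C) to the α′-bromo ketone F3. Iodide 16 is converted by iodine–lithium exchange and transmetalation (t-BuLi, −78 °C; ZnCl2) into the alkenylzinc chloride F4. A nickel-catalysed stereoconvergent Negishi coupling of the α-bromo ketone (NiCl2·glyme, bipyridine ligand, THF/DMA, 0 °C) should then give 20, with both C8 epimers of the bromide converging on the trans product.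

Step 14. Osmium may approach the other face of C8=C9, because the E alkene can turn through the ring and its two rotamers expose opposite faces; oxidation of the methylene lactone may also compete. The fallback is a Woodward cis-hydroxylation, which delivers the cis-diol to the face opposite to the one first attacked by the electrophile. It sets out from 29, which with I2 and AgOAc in wet acetic acid should give, by anti iodo-acetoxylation, acetoxonium participation and hydrolysis, the hydroxy acetate F5 (drawn as the C9 acetate). Mild methanolysis (K2CO3 cat., MeOH, −20 °C) returns diol 30.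

Further compounds

F1 | step 11 | trimethylsilyl ether of 22 | CC1=C[C@@H](O[Si](C)(C)C(C)(C)C)[C@H](C(=C)CO[Si](C)(C)C(C)(C)C)[C@@H](/C=C(\C)OCc2ccc(OC)cc2)[C@]1(O[Si](C)(C)C)/C=C\OCc3ccc(OC)cc3
F2 | step 11 | ten-membered C2=C3 trimethylsilyl enol ether | CC(C)(C)[Si](C)(C)O[C@@H]1/C=C(/C)\C(O[Si](C)(C)C)=C\[C@H](OCc3ccc(OC)cc3)[C@](C)(OCc2ccc(OC)cc2)/C=C/[C@H]1C(=C)CO[Si](C)(C)C(C)(C)C
F3 | step 9 | C8-bromo derivative of 8 (α′-bromo ketone) | CC1=C[C@@H](O[Si](C)(C)C(C)(C)C)[C@H](C(=C)CO[Si](C)(C)C(C)(C)C)C(Br)C1=O
F4 | step 9 | (E)-2-(4-methoxybenzyloxy)prop-1-enylzinc chloride | Cl[Zn]/C=C(\C)OCc1ccc(OC)cc1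
F5 | step 14 | C9 acetate of diol 30 | C=C1C(=O)O[C@@H]2/C=C(/C)C(=O)C[C@H](OCc3ccc(OC)cc3)[C@](C)(OCc4ccc(OC)cc4)[C@H](OC(C)=O)[C@@H](O)[C@@H]12
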